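If each electrophile that couples costs two nucleophiles, these flasks can be counted before anything is integrated.

the same everywhere: electrophile 2.0 mM; protic impurity 0.600 mM; time 3.0 min
- blue: nucleophile 2.10 mM
- red: nucleophile 4.20 mM
- green: nucleophile 8.40 mM

    electrophile + nucleophile → acid set free + target (k1 = 17 M⁻¹ s⁻¹)
    nucleophile + acid set free ⇌ protonated nucleophile, settled at all times (K2 = 1.9 × 10⁶ M⁻¹)
    acid set free → by-product carried off (k3 = 1.6 s⁻¹)
    electrophile + protic impurity → quenched substrate (k4 = 130 M⁻¹ s⁻¹)
    crystals ⇌ target, rate k5*(cs5 - [target]) while solid is left; crystals form when [target] > cs5 (cs5 = 1.0 mM, k5 = 0.89 s⁻¹)

- target is meant together with its crystals
- solid, in amounts per volume of the solution: crystals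
- run time (blue): 3.0 min

1. part of the electrophile that has reacted at the end, blue
2. part of the electrophile that has reacted at the end, red
3. part of the electrophile that has reacted at the end, green
4. what raising the concentration of nucleophile from its lowest to its highest value here does to the part of the electrophile that has reacted (changes below 5 percentage points count as none) (it falls / no change / it rises)

The acid set free meets nucleophile with an equilibrium constant times charged nucleophile of 4000 in blue, far above one, so the count sends it to protonated nucleophile, and a second nucleophile goes with each coupling. The protic impurity spends electrophile and no nucleophile. In blue, the part of the electrophile that the charges pay for while the acid stays in the flask, impurity charge plus half the nucleophile charge, over the electrophile charge, is 82.5 %. This nucleophile reach has its zero of scale at one, the balanced flask, and below one the nucleophile is the limiting reagent.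

Turning the nucleophile up lifts the reach to 135 % in red and 240 % in green. Turning the impurity up, other charges held, adds its own fraction, though as quenched substrate, and in blue its full share counts, since at the start it takes electrophile faster than coupling does. Turning the electrophile up shrinks both shares. Time stands outside the reach: the half-life by coupling in blue, as charged, is 0.32 min, but that belongs to the start, for the count uses up blue's free nucleophile, and acid carried off gives nucleophile back, so blue's reach marks a slowing and not a ceiling. In red, the count leaves a third of the nucleophile charge free, which gives the electrophile a pseudo-first-order half-life of 0.485 min, so red reaches 98.6 % by hand, and green, with the larger reach, goes higher still.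

The forecast, holding that “Each coupling uses two nucleophiles”, gave 85 % for blue, 2.5 percentage points above the count, then 99.7 % for red, 100 % for green, and for the trend: it rises.

The flasks give 85.0 % in blue, 99.8 % in red and 100 % in green; the trend is it rises, by 15 points. Blue stands 2.5 points above its reach of 82.5 %, with 0.344 mM of by-product carried off after 3.00 min, and left ten times as long, blue gives >99.9 %.

In red at the end, the electrophile's half-life by coupling is 0.45 min, short against 3.0 min and shorter than the 9.9 min by quenching. Red then holds 0.227 % of its electrophile charge as electrophile, 70.2 % as target and 29.5 % as quenched substrate.

A neighbour of red charged with 1.1 mM of nucleophile has a reach of 57.5 %, below one, so electrophile should remain at the end. That flask gives 64.7 %, with 35.3 % of the electrophile charge still there.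

The constants used here stand for no real mixture; the result is computed.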